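The route rests on cutting C1–C10 and C5–C6, which reads the trans ring-fusion carbons C1 and C5 of the five-membered ring as the β- and α-carbons of a cyclopentanone whose carbonyl is C4, with an alkenyl carbon (C10) on C1 and a carbinol (C6) on C5. One tandem conjugate addition–aldol therefore joins a 2-metallated penta-1,4-dien-3-yl silyl ether (C8, C9, C10, C14), (S)-4-silyloxycyclopentenone (C1–C5) and acrolein (C6, C7). It sets C1, C5 and C6 and delivers every ring carbon of the hydroazulene with two vinyl groups poised for metathesis. The precursors are just bromodiene 10, enone 11 and acrolein; an O6-tethered radical cyclization later relays C7, C11 and C12.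

Key step: step 6

Remark: atoms are numbered as in guaianes. Five-membered ring C1–C2–C3–C4–C5 (OH on C3, methylene C15 on C4); seven-membered ring C5–C6–C7–C8–C9–C10–C1 (OH on C6 and C9, methylene C14 on C10); side chain C11 (methyl C13) and C12 (acetoxy) on C7. TBS = tert-butyldimethylsilyl, TES = triethylsilyl.
Assumption: the lipase in step 2 is taken to acylate the (R)-enantiomer of 4, the usual preference when the silylalkynyl group acts as the large substituent.
Remark: compounds 17 to 24 are carried as mixtures of epimers at the acetal carbon and lactol 25 as anomers; this centre disappears in step 15.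

Step 1
Reactants: 1 (trimethylsilyl)acetylene; 2 acrolein
Product: 4 rac-5-(trimethylsilyl)pent-1-en-4-yn-3-ol, via lithium acetylide 3 (not isolated)
Conditions: n-BuLi, THF, −78 °C; then acrolein, −78 °C; aq. NH4Cl
Reagents that add atoms: none
Why: Acetylide addition: the lithium acetylide adds cleanly in a 1,2-sense to the aldehyde of acrolein at low temperature, and the racemic carbinol carbon (later C9) is resolved in step 2.

Step 2
Reactants: 4 rac-5-(trimethylsilyl)pent-1-en-4-yn-3-ol
Product: 5 (R)-5-(trimethylsilyl)pent-1-en-4-yn-3-yl acetate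
Conditions: Amano lipase AK (Pseudomonas fluorescens), vinyl acetate, hexane, 30 °C, stopped near half conversion
Reagents that add atoms: vinyl acetate, C=COC(C)=O
Why: Lipase-catalysed kinetic resolution by irreversible transesterification: by the empirical rule for lipases the enantiomer whose long silylalkynyl group fills the large pocket, (R)-4, should be acylated, which fixes C9 and lets the acetate be separated from the unreacted (S)-alcohol.

Step 3
Reactants: 5 (R)-5-(trimethylsilyl)pent-1-en-4-yn-3-yl acetate
Product: 7 (R)-pent-1-en-4-yn-3-ol, via silylated enynol 6 (not isolated)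
Conditions: K2CO3, MeOH, 0 °C to rt
Reagents that add atoms: none
Why: Carbonate in methanol cleaves the acetate by transesterification and the C(sp)–Si bond by protodesilylation in the same pot without touching the carbinol stereocentre; the volatile enynol is kept as an ether solution for step 4.

Step 4
Reactants: 7 (R)-pent-1-en-4-yn-3-ol
Product: 8 (R)-3-(tert-butyldimethylsilyloxy)pent-1-en-4-yne
Conditions: TBSCl, imidazole, CH2Cl2, 0 °C to rt
Reagents that add atoms: tert-butyldimethylsilyl chloride, CC(C)(C)[Si](C)(C)Cl
Why: Standard imidazole-promoted silylation of a secondary alcohol gives the ether that becomes the C9 silyloxy group.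

Step 5
Reactants: 8 (R)-3-(tert-butyldimethylsilyloxy)pent-1-en-4-yne
Product: 10 (R)-2-bromo-3-(tert-butyldimethylsilyloxy)penta-1,4-diene, via bromoalkenylborane 9 (not isolated)
Conditions: B-bromo-9-BBN, CH2Cl2, 0 °C; then AcOH, 0 °C to rt
Reagents that add atoms: B-bromo-9-borabicyclo[3.3.1]nonane, BrB1C2CCCC1CCC2
Why: Bromoboration of the terminal alkyne puts boron on the terminal and bromine on the internal carbon by syn addition, and protodeboronation with acetic acid leaves the 2-bromo-1-alkene; the vinyl group and the silyl ether do not react with the haloborane at 0 °C.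

Step 6
Reactants: 10 (R)-2-bromo-3-(tert-butyldimethylsilyloxy)penta-1,4-diene; 11 (S)-4-(tert-butyldimethylsilyloxy)cyclopent-2-en-1-one; 2 acrolein
Product: 15 three-component aldol adduct (4-oxo-2-silyloxycyclopentane with the C5 hydroxyallyl and C1 dienyl chains), via dienyllithium 12 (not isolated), via lithium zincate 13 (not isolated), via zinc enolate 14 (not isolated)
Conditions: t-BuLi (2 equiv), Et2O, −78 °C; Me2Zn, −78 °C; 11, THF, −78 °C; acrolein, −78 °C; aq. NH4Cl
Reagents that add atoms: none
Why: Bromine–lithium exchange gives dienyllithium 12, which Me2Zn turns into the mixed zincate 13; this transfers only its alkenyl group in a 1,4-sense to enone 11, and the regiodefined C4–C5 zinc enolate 14 is intercepted by the non-enolisable aldehyde acrolein in a 1,2-sense, so the C1–C10 and C5–C6 bonds form in one flask. The closest known reaction type is the three-component conjugate addition–enolate capture on 4-silyloxycyclopentenones used for prostaglandins, here with aldol capture. No ring is closed: the step assembles all ten ring carbons of the hydroazulene and leaves the C7 and C8 vinyl termini for the later metathesis. C1 is controlled by the C2 silyloxy group of 11 (addition to the opposite face), C5 by the new C1 substituent (the enolate reacts on the face away from it, giving the trans pattern), and C6 by a closed chair transition state in which the ring-locked E enolate and an equatorial vinyl group give the anti aldol, the C6 configuration of 37; C9 is carried unchanged from 10. The selectivities needed are 1,4- over 1,2-transfer of the dienyl group (secured by the soft zincate), reaction through the kinetic enolate without proton transfer or loss of the C2 silyloxy group (secured by −78 °C and immediate capture), and carbonyl rather than conjugate capture by acrolein (secured by the hard zinc enolate at low temperature).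

Step 7
Reactants: 15 three-component aldol adduct; 16 ethyl vinyl ether
Product: 17 C6 O-(2-bromo-1-ethoxyethyl) acetal of 15
Conditions: NBS, ethyl vinyl ether (excess), CH2Cl2, −40 to 0 °C
Reagents that add atoms: N-bromosuccinimide, O=C1CCC(=O)N1Br
Why: NBS-induced bromoacetalization: the C6 hydroxyl captures the bromonium-activated enol ether under neutral, cold conditions that spare the β-hydroxy ketone and the less nucleophilic alkenes, and the acetal both protects O6 and carries the radical precursor for step 13.

Step 8
Reactants: 17 C6 bromoacetal ketone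
Product: 18 cyclopent-2-enone (C4=O, C2=C3) with the trans C1 dienyl and C5 acetal-bearing allyl chains
Conditions: DBU, CH2Cl2, −20 to 0 °C, short contact; pH 7 buffer
Reagents that add atoms: none
Why: E1cB elimination: the amidine deprotonates the unhindered C3 methylene and the enolate expels the C2 silanolate, the standard way from 3-substituted 4-silyloxycyclopentanones to 4-substituted cyclopentenones; contact is kept short and cold so that O6 is not expelled from C6 and the double bond does not move toward C1.

Step 9
Reactants: 18 cyclopent-2-enone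
Product: 19 C3=C4 tert-butyldimethylsilyl enol ether (C2 now CH2)
Conditions: [(Ph3P)CuH]6, TBSCl, benzene, rt
Reagents that add atoms: tert-butyldimethylsilyl chloride, CC(C)(C)[Si](C)(C)Cl
Why: Copper hydride conjugate reduction with in situ O-silylation (reductive silylation) delivers hydride to C2 and traps the copper enolate as the regiodefined C3=C4 silyl enol ether, leaving the isolated alkenes, the alkyl bromide and the silyl ethers untouched.

Step 10
Reactants: 19 C3=C4 silyl enol ether
Product: 21 C4 ketone with C3 silyloxy group, via silyloxy epoxide 20 (not isolated)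
Conditions: dimethyldioxirane (acetone solution), CH2Cl2, −78 to −20 °C; then pyridinium p-toluenesulfonate (cat.), 0 °C
Reagents that add atoms: dimethyldioxirane, CC1(C)OO1
Why: Rubottom oxidation: the dioxirane epoxidizes only the electron-rich enol ether, expected on the face opposite the adjacent C5 chain (pushed pseudoaxial by the neighbouring silyloxy group), and acid-triggered opening of epoxide 20 with 1,4-silyl shift gives the silyloxy ketone with the C3 configuration of 37.

Step 11
Reactants: 21 C3-silyloxy C4 ketone
Product: 22 C4(15)-methylene compound with C3 and C9 OTBS, the O6 bromoacetal and two vinyl groups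
Conditions: Cp2TiMe2, toluene–THF, 65 °C, dark
Reagents that add atoms: dimethyltitanocene, [CH3-].[CH3-].[Ti+4].[cH-]1cccc1.[cH-]1cccc1
Why: Petasis methylenation through Cp2Ti=CH2 is non-basic, so the epimerizable C3 and C5 centres, the β-acetal oxygen and the alkyl bromide survive while the hindered ketone becomes the C4=C15 methylene.

Step 12
Reactants: 22 C4(15)-methylene triene
Product: 23 trans-fused hydroazulene with the C7=C8 ring alkene
Conditions: second-generation Grubbs catalyst (5–10 mol %), CH2Cl2 (high dilution), 40 °C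
Reagents that add atoms: none
Why: Ring-closing metathesis of the two monosubstituted vinyl groups forms C7=C8 and the cycloheptene with loss of ethylene; the 1,1-disubstituted methylenes cannot compete because closure onto them would need a cyclobutene, a bridgehead alkene or a trans-fused bicyclo[3.3.0]octene, and the trans fusion is already fixed at C1 and C5.

Step 13
Reactants: 23 hydroazulene bromoacetal
Product: 24 tricyclic 2-ethoxytetrahydrofuran (C7–C11 bond cis to O6, C8 now CH2)
Conditions: Bu3SnH, AIBN (cat.), benzene, 80 °C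
Reagents that add atoms: none
Why: Ueno–Stork radical cyclization: the primary radical from the bromoacetal adds 5-exo to C7 and can only form the cis-fused tetrahydrofuran, so the C7–C11 bond is delivered on the face of O6 (C7 as in 37); the C8 radical is reduced by Bu3SnH kept concentrated enough to outrun a homoallyl-type vinyl shift toward C10.

Step 14
Reactants: 24 tricyclic ethoxy acetal
Product: 25 lactol (C12 hemiacetal)
Conditions: AcOH–THF–H2O (3:1:1), 40 °C
Reagents that add atoms: water, O
Why: Acetal hydrolysis: mild aqueous acid opens the 2-ethoxytetrahydrofuran acetal much faster than it cleaves secondary TBS ethers.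

Step 15
Reactants: 25 lactol
Product: 26 cis-fused γ-lactone (O6–C12=O, C11 methylene)
Conditions: TEMPO (cat.), PhI(OAc)2, CH2Cl2, rt
Reagents that add atoms: none
Why: Oxoammonium-mediated oxidation converts the lactol, the only free hydroxyl, into the γ-lactone under neutral conditions and removes the acetal stereocentre.

Step 16
Reactants: 26 cis-fused γ-lactone
Product: 28 C11-methyl lactone, via lithium enolate 27 (not isolated)
Conditions: LiN(i-Pr)2, THF, −78 °C; MeI, −78 to −40 °C
Reagents that add atoms: iodomethane, CI
Why: Substrate-controlled enolate alkylation: methyl iodide approaches the lactone enolate on the convex face of the cis-fused bicycle, cis to H7 and away from the seven-membered ring, which sets C11 as in 37.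

Step 17
Reactants: 28 C11-methyl lactone
Product: 29 C6-hydroxy N-methoxy-N-methylamide
Conditions: MeNHOMe·HCl, AlMe3, CH2Cl2, 0 °C to rt; aq. potassium sodium tartrate
Reagents that add atoms: N,O-dimethylhydroxylamine hydrochloride, CNOC.Cl
Why: Aminolysis of the lactone by the aluminium amide formed from AlMe3 and the amine salt opens the ring to the Weinreb amide and frees the C6 hydroxyl without epimerizing C11; the crude hydroxy amide is silylated at once to prevent relactonization.

Step 18
Reactants: 29 C6-hydroxy Weinreb amide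
Product: 30 C6 triethylsilyl ether of the Weinreb amide
Conditions: TESOTf, 2,6-lutidine, CH2Cl2, −78 to 0 °C
Reagents that add atoms: triethylsilyl trifluoromethanesulfonate, CC[Si](CC)(CC)OS(=O)(=O)C(F)(F)F
Why: The silyl triflate with 2,6-lutidine silylates the hindered secondary C6 alcohol quickly at low temperature, and the TES ether blocks lactone and lactol formation in the next steps.

Step 19
Reactants: 30 C6-TES Weinreb amide
Product: 31 C12 aldehyde (O6 TES, O3 and O9 TBS)
Conditions: i-Bu2AlH, THF, −78 °C; aq. potassium sodium tartrate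
Reagents that add atoms: none
Why: Weinreb amide reduction: hydride addition stops at the chelated tetrahedral aluminium adduct, which releases the aldehyde only on work-up, so there is no over-reduction and C11 is not epimerized at −78 °C (the aldehyde is used crude).

Step 20
Reactants: 31 C12 aldehyde
Product: 33 C12 homoallylic alcohol (12S and 11,12-syn), via borinate 32 (not isolated)
Conditions: (−)-Ipc2B(allyl), Et2O, −78 °C; then aq. NaOH, H2O2, 0 °C to rt
Reagents that add atoms: (−)-B-allyldiisopinocampheylborane, C=CCB([C@@H]1C[C@@H]2C[C@H]([C@H]1C)C2(C)C)[C@@H]1C[C@@H]2C[C@H]([C@H]1C)C2(C)C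
Why: Brown allylboration through a chair six-membered transition state: the reagent derived from (+)-α-pinene adds allyl to the Si face of the aldehyde, which gives the 12S alcohol and coincides with the Felkin–Anh preference of the α-methyl aldehyde (11,12-syn), so reagent and substrate control are matched.

Step 21
Reactants: 33 C12 homoallylic alcohol
Product: 34 C12 acetate
Conditions: Ac2O, DMAP, pyridine, CH2Cl2, rt
Reagents that add atoms: acetic anhydride, CC(=O)OC(C)=O
Why: DMAP-catalysed acylation of the only free hydroxyl installs the C12 acetate of the target.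

Step 22
Reactants: 34 C12 acetate with terminal alkene; 35 2-methyl-2-butene
Product: 36 tris-silyl ether of the target with the complete side chain
Conditions: second-generation Hoveyda–Grubbs catalyst (5 mol %), 2-methyl-2-butene–CH2Cl2, 40 °C, sealed vessel
Reagents that add atoms: none
Why: Cross-metathesis of the monosubstituted alkene with excess 2-methyl-2-butene gives the trisubstituted isopropylidene terminus with loss of propene, while the hindered 1,1-disubstituted C14 and C15 methylenes should not react at this temperature.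

Step 23
Reactants: 36 tris-silyl ether
Product: 37 target CNP0210891.3
Conditions: HF·pyridine, pyridine, THF, 0 °C to rt
Reagents that add atoms: none
Why: Fluoride-induced desilylation with buffered HF·pyridine removes the TES and both TBS ethers under conditions too mild and non-basic to cleave or migrate the C12 acetate or to ionize the allylic alcohols.

Compound list
1 | (trimethylsilyl)acetylene | C#C[Si](C)(C)C | starting material
2 | acrolein | C=CC=O | starting material
3 | lithium (trimethylsilyl)acetylide | [Li]C#C[Si](C)(C)C | intermediate (not isolated)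
4 | rac-5-(trimethylsilyl)pent-1-en-4-yn-3-ol | C=CC(O)C#C[Si](C)(C)C | intermediate
5 | (R)-5-(trimethylsilyl)pent-1-en-4-yn-3-yl acetate | C=C[C@@H](OC(C)=O)C#C[Si](C)(C)C | intermediate
6 | (R)-5-(trimethylsilyl)pent-1-en-4-yn-3-ol | C=C[C@@H](O)C#C[Si](C)(C)C | intermediate (not isolated)
7 | (R)-pent-1-en-4-yn-3-ol | C=C[C@@H](O)C#C | intermediate
8 | (R)-3-(tert-butyldimethylsilyloxy)pent-1-en-4-yne | C=C[C@@H](O[Si](C)(C)C(C)(C)C)C#C | intermediate
9 | (R,Z)-B-[2-bromo-3-(tert-butyldimethylsilyloxy)penta-1,4-dien-1-yl]-9-borabicyclo[3.3.1]nonane | Br/C(=C\B1C2CCCC1CCC2)[C@H](O[Si](C)(C)C(C)(C)C)C=C | intermediate (not isolated)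
10 | (R)-2-bromo-3-(tert-butyldimethylsilyloxy)penta-1,4-diene | C=C[C@@H](O[Si](C)(C)C(C)(C)C)C(Br)=C | intermediate
11 | (S)-4-(tert-butyldimethylsilyloxy)cyclopent-2-en-1-one | O=C1C=C[C@@H](O[Si](C)(C)C(C)(C)C)C1 | starting material
12 | (R)-[3-(tert-butyldimethylsilyloxy)penta-1,4-dien-2-yl]lithium | [Li]C(=C)[C@H](O[Si](C)(C)C(C)(C)C)C=C | intermediate (not isolated)
13 | lithium dimethyl[(R)-3-(tert-butyldimethylsilyloxy)penta-1,4-dien-2-yl]zincate | [Li+].C[Zn-](C)C(=C)[C@H](O[Si](C)(C)C(C)(C)C)C=C | intermediate (not isolated)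
14 | lithium dimethylzincate C4–C5 enolate of the conjugate adduct (C1 dienyl trans to C2 OTBS) | [Li+].C[Zn-](C)OC1=C[C@H](C(=C)[C@H](O[Si](C)(C)C(C)(C)C)C=C)[C@@H](O[Si](C)(C)C(C)(C)C)C1 | intermediate (not isolated)
15 | three-component aldol adduct: cyclopentanone (C4=O) with the (R)-1-hydroxyprop-2-enyl chain (C6, C7) on C5, the (R)-3-(TBSO)penta-1,4-dien-2-yl chain (C10, C14, C9, C8) on C1 and OTBS on C2; C5/C1 trans, C1/C2 trans; C1, C5, C6, C9 as in 37 | O=C1[C@@H]([C@H](O)C=C)[C@H](C(=C)[C@H](O[Si](C)(C)C(C)(C)C)C=C)[C@@H](O[Si](C)(C)C(C)(C)C)C1 | intermediate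
16 | ethyl vinyl ether | C=COCC | starting material
17 | bromoacetal of 15: O6 carries a 2-bromo-1-ethoxyethyl group (both acetal epimers) | O=C1[C@@H]([C@H](OC(OCC)CBr)C=C)[C@H](C(=C)[C@H](O[Si](C)(C)C(C)(C)C)C=C)[C@@H](O[Si](C)(C)C(C)(C)C)C1 | intermediate
18 | cyclopent-2-enone (C4=O, C2=C3) with the C1 dienyl chain and the C5 chain bearing the O6 bromoacetal and vinyl group, trans | O=C1C=C[C@@H](C(=C)[C@H](O[Si](C)(C)C(C)(C)C)C=C)[C@@H]1[C@H](OC(OCC)CBr)C=C | intermediate
19 | C3=C4 TBS enol ether of the 2,3-dihydro ketone (C2 is CH2) | CC(C)(C)[Si](C)(C)OC1=CC[C@@H](C(=C)[C@H](O[Si](C)(C)C(C)(C)C)C=C)[C@@H]1[C@H](OC(OCC)CBr)C=C | intermediate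
20 | 3,4-epoxide of 19, epoxide oxygen anti to the C5 chain | CC(C)(C)[Si](C)(C)O[C@@]12O[C@H]2C[C@@H](C(=C)[C@H](O[Si](C)(C)C(C)(C)C)C=C)[C@@H]1[C@H](OC(OCC)CBr)C=C | intermediate (not isolated)
21 | C4 ketone with C3 OTBS trans to the C5 chain and cis to the C1 chain (C3 as in 37) | O=C1[C@@H](O[Si](C)(C)C(C)(C)C)C[C@@H](C(=C)[C@H](O[Si](C)(C)C(C)(C)C)C=C)[C@@H]1[C@H](OC(OCC)CBr)C=C | intermediate
22 | C4(15)-methylene cyclopentane: C3 OTBS, C5 chain with O6 bromoacetal and vinyl, C1 dienyl chain with C9 OTBS | C=C1[C@@H]([C@H](OC(OCC)CBr)C=C)[C@H](C(=C)[C@H](O[Si](C)(C)C(C)(C)C)C=C)C[C@@H]1O[Si](C)(C)C(C)(C)C | intermediate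
23 | trans-fused hydroazulene with C7=C8, C4=C15 and C10=C14 alkenes, C3 and C9 OTBS, O6 bromoacetal | C=C1[C@H]2[C@H](OC(OCC)CBr)C=C[C@@H](O[Si](C)(C)C(C)(C)C)C(=C)[C@@H]2C[C@@H]1O[Si](C)(C)C(C)(C)C | intermediate
24 | tricyclic 2-ethoxytetrahydrofuran (O6–C12 acetal, C11 methylene, C7–C11 bond cis to O6, C8 is CH2) | C=C1[C@H]2[C@H]3[C@H](CC(OCC)O3)C[C@@H](O[Si](C)(C)C(C)(C)C)C(=C)[C@@H]2C[C@@H]1O[Si](C)(C)C(C)(C)C | intermediate
25 | lactol (C12 hemiacetal, anomers) | C=C1[C@H]2[C@H]3[C@H](CC(O)O3)C[C@@H](O[Si](C)(C)C(C)(C)C)C(=C)[C@@H]2C[C@@H]1O[Si](C)(C)C(C)(C)C | intermediate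
26 | cis-fused γ-lactone (O6–C12=O, C11 methylene) | C=C1[C@H]2[C@H]3[C@H](CC(=O)O3)C[C@@H](O[Si](C)(C)C(C)(C)C)C(=C)[C@@H]2C[C@@H]1O[Si](C)(C)C(C)(C)C | intermediate
27 | lithium enolate of lactone 26 | C=C1[C@H]2[C@H]3[C@H](C=C(O[Li])O3)C[C@@H](O[Si](C)(C)C(C)(C)C)C(=C)[C@@H]2C[C@@H]1O[Si](C)(C)C(C)(C)C | intermediate (not isolated)
28 | C11-methyl cis-fused γ-lactone, methyl on the convex face (C11 as in 37) | C=C1[C@H]2[C@H]3[C@H]([C@H](C)C(=O)O3)C[C@@H](O[Si](C)(C)C(C)(C)C)C(=C)[C@@H]2C[C@@H]1O[Si](C)(C)C(C)(C)C | intermediate
29 | C6-hydroxy C12 N-methoxy-N-methylamide (opened lactone) | C=C1[C@H]2[C@H](O)[C@H]([C@H](C)C(=O)N(C)OC)C[C@@H](O[Si](C)(C)C(C)(C)C)C(=C)[C@@H]2C[C@@H]1O[Si](C)(C)C(C)(C)C | intermediate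
30 | C6 TES ether of amide 29 | C=C1[C@H]2[C@H](O[Si](CC)(CC)CC)[C@H]([C@H](C)C(=O)N(C)OC)C[C@@H](O[Si](C)(C)C(C)(C)C)C(=C)[C@@H]2C[C@@H]1O[Si](C)(C)C(C)(C)C | intermediate
31 | C12 aldehyde with O6 TES and O3, O9 TBS | C=C1[C@H]2[C@H](O[Si](CC)(CC)CC)[C@H]([C@H](C)C=O)C[C@@H](O[Si](C)(C)C(C)(C)C)C(=C)[C@@H]2C[C@@H]1O[Si](C)(C)C(C)(C)C | intermediate
32 | diisopinocampheylborinate of alcohol 33 | C=C1[C@H]2[C@H](O[Si](CC)(CC)CC)[C@H]([C@H](C)[C@H](CC=C)OB([C@@H]3C[C@@H]4C[C@H]([C@H]3C)C4(C)C)[C@@H]3C[C@@H]4C[C@H]([C@H]3C)C4(C)C)C[C@@H](O[Si](C)(C)C(C)(C)C)C(=C)[C@@H]2C[C@@H]1O[Si](C)(C)C(C)(C)C | intermediate (not isolated)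
33 | (12S)-homoallylic alcohol, 11,12-syn | C=C1[C@H]2[C@H](O[Si](CC)(CC)CC)[C@H]([C@H](C)[C@H](CC=C)O)C[C@@H](O[Si](C)(C)C(C)(C)C)C(=C)[C@@H]2C[C@@H]1O[Si](C)(C)C(C)(C)C | intermediate
34 | C12 acetate of 33 | C=C1[C@H]2[C@H](O[Si](CC)(CC)CC)[C@H]([C@H](C)[C@H](CC=C)OC(C)=O)C[C@@H](O[Si](C)(C)C(C)(C)C)C(=C)[C@@H]2C[C@@H]1O[Si](C)(C)C(C)(C)C | intermediate
35 | 2-methyl-2-butene | CC=C(C)C | starting material
36 | tris-silyl ether of the target (O6 TES, O3 and O9 TBS) with the 4-methylpent-3-enyl terminus | C=C1[C@H]2[C@H](O[Si](CC)(CC)CC)[C@H]([C@H](C)[C@H](CC=C(C)C)OC(C)=O)C[C@@H](O[Si](C)(C)C(C)(C)C)C(=C)[C@@H]2C[C@@H]1O[Si](C)(C)C(C)(C)C | intermediate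
37 | CNP0210891.3 (1R,3S,5S,6R,7S,9R,11S,12S in the numbering above) | C=C1[C@H]2[C@H](O)[C@H]([C@H](C)[C@H](CC=C(C)C)OC(C)=O)C[C@@H](O)C(=C)[C@@H]2C[C@@H]1O | target

Total step count: 23. Longest linear sequence: 23 steps, from 1 and 2 to 37 (11, 16 and 35 are bought).

Steps most likely to fail

Step 6. The aldol capture may partly run through boat or open transition states, be reversible, or take the conjugate course on acrolein, which would erode the C6 configuration and the yield. The fallback separates the two bond formations and sets out from 10 and 11. The conjugate addition is run as in step 6 and the enolate 14 is silylated (Me3SiCl, Et3N, −78 °C) to the isolable trimethylsilyl enol ether F1. Silicon–boron exchange with Bu2BOTf (CH2Cl2, −78 °C) gives the dibutylboron enolate F2. Its tight chair transition state with acrolein at −78 °C should give the anti boron aldolate F3. Work-up with methanol and pH 7 buffer releases 15, where the route is rejoined.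

Step 10. The oxidant may attack the enol ether on the face syn to the C5 chain, because the C1 dienyl group shields the other face, and so give the C3 epimer. The fallback replaces substrate control by reagent control and sets out from 18. Conjugate reduction with LiBH(s-Bu)3 (THF, −78 °C) gives the lithium enolate F4. This is hydroxylated at −78 °C with the matched enantiomer of (camphorsulfonyl)oxaziridine, chosen on small scale, to the C3 hydroxy ketone F5. Silylation with TBSOTf and 2,6-lutidine returns to the route at 21.

Step 8. After loss of the C2 silanolate the amidine may deprotonate the enone at C5 or C1. That would cause β-elimination of O6 or migration of the double bond into conjugation with the C10 alkene. The fallback generates the C3 enolate reductively, with no Brønsted base present, and sets out from 17. Kinetic enolization with in situ silylation (LiN(SiMe3)2, Me3SiCl, THF, −78 °C) gives the C3=C4 trimethylsilyl enol ether F6, which keeps the C2 silyloxy group. NBS (THF, −78 °C) converts it into the C3 bromo ketone F7. SmI2 (2 equiv, THF, −78 °C) reduces the carbon–bromine bond, and the samarium enolate expels the C2 silanolate, a reductive β-elimination of an α-halo β-oxygenated ketone. This gives 18, where the route is rejoined.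

Further compounds
F1 | step 6 | C4–C5 trimethylsilyl enol ether of the conjugate adduct | C[Si](C)(C)OC1=C[C@H](C(=C)[C@H](O[Si](C)(C)C(C)(C)C)C=C)[C@@H](O[Si](C)(C)C(C)(C)C)C1
F2 | step 6 | C4–C5 dibutylboron enolate of the conjugate adduct | CCCCB(CCCC)OC1=C[C@H](C(=C)[C@H](O[Si](C)(C)C(C)(C)C)C=C)[C@@H](O[Si](C)(C)C(C)(C)C)C1
F3 | step 6 | O6 dibutylboron aldolate of 15 | O=C1[C@@H]([C@H](OB(CCCC)CCCC)C=C)[C@H](C(=C)[C@H](O[Si](C)(C)C(C)(C)C)C=C)[C@@H](O[Si](C)(C)C(C)(C)C)C1
F4 | step 10 | C3=C4 lithium enolate from conjugate reduction of 18 | [Li]OC1=CC[C@@H](C(=C)[C@H](O[Si](C)(C)C(C)(C)C)C=C)[C@@H]1[C@H](OC(OCC)CBr)C=C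
F5 | step 10 | C3-hydroxy C4 ketone (C3 as in 37) | O=C1[C@@H](O)C[C@@H](C(=C)[C@H](O[Si](C)(C)C(C)(C)C)C=C)[C@@H]1[C@H](OC(OCC)CBr)C=C
F6 | step 8 | C3=C4 trimethylsilyl enol ether of 17 with the C2 OTBS retained | C[Si](C)(C)OC1=C[C@H](O[Si](C)(C)C(C)(C)C)[C@@H](C(=C)[C@H](O[Si](C)(C)C(C)(C)C)C=C)[C@@H]1[C@H](OC(OCC)CBr)C=C
F7 | step 8 | C3-bromo derivative of ketone 17 (either C3 epimer) | O=C1C(Br)[C@H](O[Si](C)(C)C(C)(C)C)[C@@H](C(=C)[C@H](O[Si](C)(C)C(C)(C)C)C=C)[C@@H]1[C@H](OC(OCC)CBr)C=C
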